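## Retrosynthetic overview

1. Target ⇐ oxidation of the C4 hydroxymethyl group of a cis-fused bicyclic alcohol (last step). Labdane numbering is used throughout.
2. Rings A then B, in one operation ⇐ cationic chair–chair bicyclization of an acyclic all-cis epoxy-diene, mirroring the head-to-tail cyclization of an all-cis C20 chain by a labdane-type cyclase. An (S)-2-methyloxirane initiates (C4–C5 bond), the cis C5=C10 alkene gives the cis ring fusion, and a cis allylsilane terminates (C9–C10 bond, exocyclic C8=C17).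
3. Oxirane ⇐ methyl ketone by catalytic asymmetric methylene transfer. C13 ⇐ Cu-catalysed asymmetric 1,4-addition of the C12 Grignard reagent to methyl crotonate.
4. The two cis trisubstituted alkenes ⇐ two stereoretentive Ni-catalysed Grignard ring openings of 5-substituted 2,3-dihydrofurans.
5. Building blocks: a chloro-ketal, 5-methyl-2,3-dihydrofuran, 2,3-dihydrofuran, ICH2SiMe3 and methyl crotonate.

Assumption: the SMILES is taken literally as (4S,5R,9R,10S,13R), a cis-fused decalin with H-5, CH3-10 and the C9 side chain on one face and CO2H on the other; the ligand antipodes named in steps 6 and 8 are those taken to give (13R) and the (S)-oxirane, and the mirror-image ligand is used if the measured sense is opposite.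

## Route

Step 1
Reactants: 1 2-(3-chloropropyl)-2-methyl-1,3-dioxolane; 2 5-methyl-2,3-dihydrofuran
Product: 4 (3Z)-4-methyl-7-(2-methyl-1,3-dioxolan-2-yl)hept-3-en-1-ol, via Grignard reagent 3 (not isolated)
Conditions: Mg, THF, 60 °C; then 2, NiCl2(PPh3)2 (5 mol%), toluene, 80 °C; aqueous work-up
Reagents that add atoms: none
Why: Wenkert-type Kumada coupling in which zerovalent nickel inserts into the vinylic C–O bond of the cyclic enol ether and the Grignard carbon takes the place of the ring oxygen with retention, so the new chain is cis to the CH2CH2OH arm (the cis C5=C10 alkene).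

Step 2
Reactants: 4 (3Z)-4-methyl-7-(2-methyl-1,3-dioxolan-2-yl)hept-3-en-1-ol
Product: 5 2-[(4Z)-7-bromo-4-methylhept-4-en-1-yl]-2-methyl-1,3-dioxolane
Conditions: CBr4, PPh3, 2,6-lutidine, CH2Cl2, 0 °C
Reagents that add atoms: carbon tetrabromide BrC(Br)(Br)Br
Why: Appel bromination of a primary alcohol under buffered, non-acidic conditions that leave the ketal and the alkene geometry untouched.

Step 3
Reactants: 6 2,3-dihydrofuran; 7 (iodomethyl)trimethylsilane
Product: 9 [(4,5-dihydrofuran-2-yl)methyl]trimethylsilane, via 5-lithio-2,3-dihydrofuran 8 (not isolated)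
Conditions: t-BuLi, THF, −78 → 0 °C; then 7, THF/DMPU, −40 °C → rt
Reagents that add atoms: none
Why: α-lithiation of the enol ether at the sp2 C–H next to oxygen, then SN2 alkylation with the primary iodide.

Step 4
Reactants: 5 2-[(4Z)-7-bromo-4-methylhept-4-en-1-yl]-2-methyl-1,3-dioxolane; 9 [(4,5-dihydrofuran-2-yl)methyl]trimethylsilane
Product: 11 (3E,7Z)-8-methyl-11-(2-methyl-1,3-dioxolan-2-yl)-4-[(trimethylsilyl)methyl]undeca-3,7-dien-1-ol, via Grignard reagent 10 (not isolated)
Conditions: Mg, THF, rt; then 9, NiCl2(PPh3)2 (5 mol%), toluene, 70 °C; aqueous work-up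
Reagents that add atoms: none
Why: the same stereoretentive Ni-catalysed Kumada coupling of a cyclic enol ether, which puts the incoming chain (C7) cis to the CH2CH2OH arm (C11) and leaves CH2SiMe3 trans; the descriptor is E only because Si outranks C.

Step 5
Reactants: 11 (3E,7Z)-8-methyl-11-(2-methyl-1,3-dioxolan-2-yl)-4-[(trimethylsilyl)methyl]undeca-3,7-dien-1-ol
Product: 12 2-[(4Z,8E)-11-bromo-4-methyl-8-[(trimethylsilyl)methyl]undeca-4,8-dien-1-yl]-2-methyl-1,3-dioxolane
Conditions: CBr4, PPh3, 2,6-lutidine, CH2Cl2, 0 °C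
Reagents that add atoms: carbon tetrabromide BrC(Br)(Br)Br
Why: Appel bromination; the neutral, buffered medium avoids protodesilylation of the allylsilane and ketal cleavage.

Step 6
Reactants: 12 2-[(4Z,8E)-11-bromo-4-methyl-8-[(trimethylsilyl)methyl]undeca-4,8-dien-1-yl]-2-methyl-1,3-dioxolane; 13 methyl (2E)-but-2-enoate
Product: 15 methyl (3R,6E,10Z)-3,11-dimethyl-14-(2-methyl-1,3-dioxolan-2-yl)-7-[(trimethylsilyl)methyl]tetradeca-6,10-dienoate, via Grignard reagent 14 (not isolated)
Conditions: Mg, Et2O, rt; then slow addition to 13, CuBr·SMe2 (5 mol%), (S)-1-[(R)-2-(diphenylphosphino)ferrocenyl]ethyldicyclohexylphosphine (6 mol%), t-BuOMe, −75 °C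
Reagents that add atoms: none
Why: Cu-catalysed asymmetric conjugate addition of a primary alkyl Grignard reagent to a crotonate, in which the chiral diphosphine complex of monovalent copper delivers the alkyl group to one face of the β-carbon and sets C13 as R; 1,4-addition outruns 1,2-addition at −75 °C.

Step 7
Reactants: 15 methyl (3R,6E,10Z)-3,11-dimethyl-14-(2-methyl-1,3-dioxolan-2-yl)-7-[(trimethylsilyl)methyl]tetradeca-6,10-dienoate
Product: 16 methyl (3R,6E,10Z)-3,11-dimethyl-15-oxo-7-[(trimethylsilyl)methyl]hexadeca-6,10-dienoate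
Conditions: PPTS (cat.), acetone/H2O 10:1, 50 °C
Reagents that add atoms: water O
Why: mild acid-catalysed ketal hydrolysis (transketalization to acetone), weak enough to spare the allylsilane, the methyl ester and the alkene geometry.

Step 8
Reactants: 16 methyl (3R,6E,10Z)-3,11-dimethyl-15-oxo-7-[(trimethylsilyl)methyl]hexadeca-6,10-dienoate
Product: 17 methyl (3R,6E,10Z)-3,11-dimethyl-14-[(2S)-2-methyloxiran-2-yl]-7-[(trimethylsilyl)methyl]tetradeca-6,10-dienoate
Conditions: trimethylsulfoxonium iodide, NaH, THF (ylide pre-formed); LaLi3[(S)-binaphthoxide]3 (5 mol%), tris(2,4,6-trimethoxyphenyl)phosphine oxide (5 mol%), 5 Å MS, THF, rt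
Reagents that add atoms: trimethylsulfoxonium iodide C[S+](C)(C)=O.[I-]
Why: catalytic asymmetric Corey–Chaykovsky epoxidation in which the La/Li binaphthoxide binds ketone and ylide and delivers CH2 to one face of the methyl ketone, setting the quaternary oxirane carbon (future C4) as S; the ester reacts far more slowly with the sulfoxonium ylide at rt.

Step 9
Reactants: 17 methyl (3R,6E,10Z)-3,11-dimethyl-14-[(2S)-2-methyloxiran-2-yl]-7-[(trimethylsilyl)methyl]tetradeca-6,10-dienoate
Product: 18 methyl (3R)-5-[(1R,4aR,5S,8aS)-5-(hydroxymethyl)-5,8a-dimethyl-2-methylidenedecahydronaphthalen-1-yl]-3-methylpentanoate (labdane 4S,5R,9R,10S,13R; cis-fused, CH2OH trans to the angular methyl)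
Conditions: MeAlCl2 (2.2 equiv), CH2Cl2, −78 °C; then aq. HCl work-up
Reagents that add atoms: none
Why: Proposed new method: MeAlCl2 ionises the oxirane at its tertiary carbon while the C5=C10 alkene attacks from the back (inversion at C4, with the bulky CH2O–Al arm equatorial so that the (S)-oxirane selects one alkene face), the cis alkene closes ring A in a chair to the C10 cation, the cis allylsilane closes ring B in a second chair (cis fusion, C11 cis to the C10 methyl) and loss of the silyl group fixes the exocyclic C8=C17 alkene, following the Stork–Eschenmoser rule for cis alkenes; the closest known reaction types are Lewis-acid epoxy-polyene cyclizations of trisubstituted oxiranes with allylsilane terminators and Friedel–Crafts cyclialkylations of 2,2-disubstituted oxiranes.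

Step 10
Reactants: 18 methyl (3R)-5-[(1R,4aR,5S,8aS)-5-(hydroxymethyl)-5,8a-dimethyl-2-methylidenedecahydronaphthalen-1-yl]-3-methylpentanoate
Product: 19 (1S,4aS,5R,8aR)-5-[(3R)-5-methoxy-3-methyl-5-oxopentyl]-1,4a-dimethyl-6-methylidenedecahydronaphthalene-1-carboxylic acid (target)
Conditions: CrO3, H2SO4, H2O (Jones reagent), acetone, 0 °C
Reagents that add atoms: water O
Why: Jones oxidation takes the neopentyl primary alcohol through the aldehyde hydrate to the acid with hexavalent chromium, touching neither the exocyclic alkene nor the methyl ester, and no stereocentre is epimerizable.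

## Compound list

1 | 2-(3-chloropropyl)-2-methyl-1,3-dioxolane | CC1(CCCCl)OCCO1 | starting material
2 | 5-methyl-2,3-dihydrofuran | CC1=CCCO1 | starting material
3 | [3-(2-methyl-1,3-dioxolan-2-yl)propyl]magnesium chloride | CC1(CCC[Mg]Cl)OCCO1 | intermediate
4 | (3Z)-4-methyl-7-(2-methyl-1,3-dioxolan-2-yl)hept-3-en-1-ol | OCC/C=C(C)\CCCC1(C)OCCO1 | intermediate
5 | 2-[(4Z)-7-bromo-4-methylhept-4-en-1-yl]-2-methyl-1,3-dioxolane | BrCC/C=C(C)\CCCC1(C)OCCO1 | intermediate
6 | 2,3-dihydrofuran | C1=COCC1 | starting material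
7 | (iodomethyl)trimethylsilane | C[Si](C)(C)CI | starting material
8 | 5-lithio-2,3-dihydrofuran | [Li]C1=CCCO1 | intermediate
9 | [(4,5-dihydrofuran-2-yl)methyl]trimethylsilane | C[Si](C)(C)CC1=CCCO1 | intermediate
10 | [(3Z)-4-methyl-7-(2-methyl-1,3-dioxolan-2-yl)hept-3-en-1-yl]magnesium bromide | Br[Mg]CC/C=C(C)\CCCC1(C)OCCO1 | intermediate
11 | (3E,7Z)-8-methyl-11-(2-methyl-1,3-dioxolan-2-yl)-4-[(trimethylsilyl)methyl]undeca-3,7-dien-1-ol | OCC/C=C(C[Si](C)(C)C)\CC/C=C(C)\CCCC1(C)OCCO1 | intermediate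
12 | 2-[(4Z,8E)-11-bromo-4-methyl-8-[(trimethylsilyl)methyl]undeca-4,8-dien-1-yl]-2-methyl-1,3-dioxolane | BrCC/C=C(C[Si](C)(C)C)\CC/C=C(C)\CCCC1(C)OCCO1 | intermediate
13 | methyl (2E)-but-2-enoate | C/C=C/C(=O)OC | starting material
14 | [(3E,7Z)-8-methyl-11-(2-methyl-1,3-dioxolan-2-yl)-4-[(trimethylsilyl)methyl]undeca-3,7-dien-1-yl]magnesium bromide | Br[Mg]CC/C=C(C[Si](C)(C)C)\CC/C=C(C)\CCCC1(C)OCCO1 | intermediate
15 | methyl (3R,6E,10Z)-3,11-dimethyl-14-(2-methyl-1,3-dioxolan-2-yl)-7-[(trimethylsilyl)methyl]tetradeca-6,10-dienoate | COC(=O)C[C@H](C)CC/C=C(C[Si](C)(C)C)\CC/C=C(C)\CCCC1(C)OCCO1 | intermediate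
16 | methyl (3R,6E,10Z)-3,11-dimethyl-15-oxo-7-[(trimethylsilyl)methyl]hexadeca-6,10-dienoate | COC(=O)C[C@H](C)CC/C=C(C[Si](C)(C)C)\CC/C=C(C)\CCCC(C)=O | intermediate
17 | methyl (3R,6E,10Z)-3,11-dimethyl-14-[(2S)-2-methyloxiran-2-yl]-7-[(trimethylsilyl)methyl]tetradeca-6,10-dienoate | COC(=O)C[C@H](C)CC/C=C(C[Si](C)(C)C)\CC/C=C(C)\CCC[C@@]1(C)CO1 | intermediate
18 | methyl (3R)-5-[(1R,4aR,5S,8aS)-5-(hydroxymethyl)-5,8a-dimethyl-2-methylidenedecahydronaphthalen-1-yl]-3-methylpentanoate | C=C1CC[C@@H]2[C@@](C)(CCC[C@]2(C)CO)[C@@H]1CC[C@@H](C)CC(=O)OC | intermediate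
19 | (1S,4aS,5R,8aR)-5-[(3R)-5-methoxy-3-methyl-5-oxopentyl]-1,4a-dimethyl-6-methylidenedecahydronaphthalene-1-carboxylic acid | C=C1CC[C@@H]2[C@@](C)(CCC[C@]2(C)C(=O)O)[C@@H]1CC[C@@H](C)CC(=O)OC | target

## Step count

Total steps: 10. Longest linear sequence: 9 (steps 1, 2, 4, 5, 6, 7, 8, 9, 10); step 3 is the side branch.

## Steps most likely to fail, with fallbacks

1. Step 9, the bicyclization. The oxirane may rearrange to an aldehyde by a 1,2-hydride shift, stop after ring A, or select the alkene face poorly. The fallback changes the initiator from an oxirane to a thiiranium ion; it sets out from ketone 16 and comes back at target 19.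
   - Ketone 16 is epoxidised as in step 8 but with the mirror-image LaLi3 catalyst, giving methyl (3R,6E,10Z)-3,11-dimethyl-14-[(2R)-2-methyloxiran-2-yl]-7-[(trimethylsilyl)methyl]tetradeca-6,10-dienoate F1. The opposite oxirane is needed because this path inverts C4 twice.
   - PhSH/Et3N in MeOH opens F1 at its CH2 to methyl (3R,6E,10Z,15R)-15-hydroxy-3,11,15-trimethyl-16-(phenylsulfanyl)-7-[(trimethylsilyl)methyl]hexadeca-6,10-dienoate F2.
   - BF3·OEt2 in CH2Cl2 at −78 °C ionises the tertiary alcohol with sulfur participation (first inversion). The diene–allylsilane opens the thiiranium ion at its tertiary carbon (second inversion) in the same chair–chair cascade, giving methyl (3R)-5-[(1R,4aR,5S,8aS)-5,8a-dimethyl-2-methylidene-5-[(phenylsulfanyl)methyl]decahydronaphthalen-1-yl]-3-methylpentanoate F3.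
   - NaIO4 in MeOH/H2O gives methyl (3R)-5-[(1R,4aR,5S,8aS)-5,8a-dimethyl-2-methylidene-5-[(phenylsulfinyl)methyl]decahydronaphthalen-1-yl]-3-methylpentanoate F4.
   - Pummerer rearrangement (TFAA, 2,6-lutidine, then aq. NaHCO3) gives methyl (3R)-5-[(1R,4aR,5S,8aS)-5-formyl-5,8a-dimethyl-2-methylidenedecahydronaphthalen-1-yl]-3-methylpentanoate F5.
   - Pinnick oxidation (NaClO2, NaH2PO4, 2-methyl-2-butene, t-BuOH/H2O) gives 19.

2. Step 4, the Ni-catalysed coupling of a β-hydrogen-bearing homoallylic Grignard reagent with the acid-sensitive silylmethyl dihydrofuran. Risks are reduction, loss of alkene geometry and decomposition of 9; step 1 shares the first two to a lesser degree. The fallback builds the same alkene by alkyne carbometalation; it sets out from bromide 5 and comes back at 11.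
   - Dilithiated but-3-yn-1-ol (n-BuLi, 2 equiv, THF/DMPU) is alkylated with 5 to give (7Z)-8-methyl-11-(2-methyl-1,3-dioxolan-2-yl)undec-7-en-3-yn-1-ol F6.
   - Alkoxide-directed syn-carbomagnesiation with Me3SiCH2MgCl and catalytic Fe(acac)3 (trivalent iron precatalyst, THF, 0 °C → rt) adds CH2SiMe3 to the distal alkyne carbon and, after protonation, H cis to it. The old chain is therefore cis to the CH2CH2OH arm, which is 11.

3. Step 6, the catalytic asymmetric conjugate addition with a functionalised Grignard reagent. Risks are modest ee and 1,2-addition. The fallback replaces catalyst control by an auxiliary; it sets out from bromide 12 (through Grignard reagent 14) and comes back at 15.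
   - (4R)-4-Phenyl-1,3-oxazolidin-2-one is acylated with crotonyl chloride (n-BuLi, THF, −78 °C) to (4R)-3-[(2E)-but-2-enoyl]-4-phenyl-1,3-oxazolidin-2-one F7.
   - Reagent 14 with CuBr·SMe2 (THF/Me2S, −40 °C) adds to the Mg-chelated s-cis imide on the face away from the phenyl group. This gives (4R)-3-[(3R,6E,10Z)-3,11-dimethyl-14-(2-methyl-1,3-dioxolan-2-yl)-7-[(trimethylsilyl)methyl]tetradeca-6,10-dienoyl]-4-phenyl-1,3-oxazolidin-2-one F8.
   - NaOMe in MeOH at 0 °C releases 15 and the auxiliary.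

## Further compounds

F1 | step 9 | methyl (3R,6E,10Z)-3,11-dimethyl-14-[(2R)-2-methyloxiran-2-yl]-7-[(trimethylsilyl)methyl]tetradeca-6,10-dienoate | COC(=O)C[C@H](C)CC/C=C(C[Si](C)(C)C)\CC/C=C(C)\CCC[C@]1(C)CO1
F2 | step 9 | methyl (3R,6E,10Z,15R)-15-hydroxy-3,11,15-trimethyl-16-(phenylsulfanyl)-7-[(trimethylsilyl)methyl]hexadeca-6,10-dienoate | COC(=O)C[C@H](C)CC/C=C(C[Si](C)(C)C)\CC/C=C(C)\CCC[C@@](C)(O)CSc1ccccc1
F3 | step 9 | methyl (3R)-5-[(1R,4aR,5S,8aS)-5,8a-dimethyl-2-methylidene-5-[(phenylsulfanyl)methyl]decahydronaphthalen-1-yl]-3-methylpentanoate | C=C1CC[C@@H]2[C@@](C)(CCC[C@]2(C)CSc3ccccc3)[C@@H]1CC[C@@H](C)CC(=O)OC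
F4 | step 9 | methyl (3R)-5-[(1R,4aR,5S,8aS)-5,8a-dimethyl-2-methylidene-5-[(phenylsulfinyl)methyl]decahydronaphthalen-1-yl]-3-methylpentanoate | C=C1CC[C@@H]2[C@@](C)(CCC[C@]2(C)CS(=O)c3ccccc3)[C@@H]1CC[C@@H](C)CC(=O)OC
F5 | step 9 | methyl (3R)-5-[(1R,4aR,5S,8aS)-5-formyl-5,8a-dimethyl-2-methylidenedecahydronaphthalen-1-yl]-3-methylpentanoate | C=C1CC[C@@H]2[C@@](C)(CCC[C@]2(C)C=O)[C@@H]1CC[C@@H](C)CC(=O)OC
F6 | step 4 | (7Z)-8-methyl-11-(2-methyl-1,3-dioxolan-2-yl)undec-7-en-3-yn-1-ol | OCCC#CCC/C=C(C)\CCCC1(C)OCCO1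
F7 | step 6 | (4R)-3-[(2E)-but-2-enoyl]-4-phenyl-1,3-oxazolidin-2-one | C/C=C/C(=O)N1[C@H](c2ccccc2)COC1=O
F8 | step 6 | (4R)-3-[(3R,6E,10Z)-3,11-dimethyl-14-(2-methyl-1,3-dioxolan-2-yl)-7-[(trimethylsilyl)methyl]tetradeca-6,10-dienoyl]-4-phenyl-1,3-oxazolidin-2-one | O=C(C[C@H](C)CC/C=C(C[Si](C)(C)C)\CC/C=C(C)\CCCC1(C)OCCO1)N1[C@H](c2ccccc2)COC1=O
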